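## Analysis of the target

Target 16, (R)-1-(3,4-dihydroxy-5-methoxyphenyl)-5-hydroxy-7-(4-hydroxy-3-methoxyphenyl)heptan-3-one, is an open-chain diarylheptanoid with no ring other than its two arenes. The chain is numbered from C1, which carries ring B (3,4-dihydroxy-5-methoxyphenyl), to C7, which carries ring A (4-hydroxy-3-methoxyphenyl); C3 is a ketone and C5 a secondary carbinol. C5 is the only stereocentre and is (R); it has no neighbouring stereocentre to relay from and lies between two methylene groups, C4 and C6, that differ only one atom further out. The C3/C5 β-hydroxy ketone can lose water by an E1cB path or cleave by retro-aldol reaction under base, the free catechol of ring B is oxidised by air, and three phenols must be freed at the end under conditions that respect both. The skeleton is easy; the difficulty is to set one isolated carbinol in a single absolute sense and to join two aryl-ethyl ends that differ by one ring oxygen without confusing them. The strategy rests on C6 and C7: they are plain CH2 groups between ring A and C5, so they can be carried as a C6=C7 alkene that is saturated in the same hydrogenation that frees the phenols. With that alkene in place C5 is a vinyl carbinol, available enantiopure from a five-carbon hydroxy ester, and ring A enters as a styrene. In every alkene-bearing intermediate the same spatial arrangement at C5 is labelled (S), because the alkenyl carbon outranks C4; the label returns to (R) when C6 becomes CH2.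

## Retrosynthetic reasoning

**16 ⇒ 15.** The last operation is a heterogeneous hydrogenation that does two jobs. Working backwards, the three phenols become benzyl ethers and the C6–C7 single bond becomes an (E)-alkene, which gives 15. The gain is that the phenols and the catechol stay masked throughout and appear only in a final neutral step. The forward reaction has to saturate the alkene before the allylic C5–O bond can be cleaved.

**15 ⇒ 12 + 14.** The C6=C7 double bond is cut into two terminal alkenes, the vinyl carbinol 12 and the ring A styrene 14. This is the one bond of the chain whose formation leaves nothing behind after hydrogenation, and it is remote from the ketone, so no enolate chemistry is involved in the union. It divides the molecule into a one-step styrene and a ketone that carries everything else, including the stereocentre. The forward reaction, a ruthenium-catalysed cross-metathesis, must favour the cross product over the homodimers and must leave the allylic stereocentre and the β-hydroxy ketone untouched; the alkene geometry is not critical because the bond is later saturated.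

**14 ⇒ 13.** The vinyl group of 14 is traced to the aldehyde carbon of 13, which is bought with the benzyl ether already in place. The forward reaction is a one-carbon olefination.

**12 ⇒ 4 + 11.** The C2–C3 bond between the carbonyl carbon and the ring B arm is cut, giving the Weinreb amide 4 as the acyl partner and the primary Grignard reagent 11. Cutting at C3–C4 or C4–C5 instead would mean an aldol reaction that has to create C5 on an acyclic methyl ketone with weak control. Here the stereocentre sits in the small piece 4 and is only carried along. The forward reaction must stop at the ketone and must tolerate the free hydroxyl at the cost of one equivalent of 11.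

**11 ⇒ 10 ⇒ 9 ⇒ 7 ⇒ 6 ⇒ 5.** The organomagnesium 11 comes from bromide 10, and its C–Br bond from the primary alcohol 9. The C–O bond of 9 is traced through the borane 8 to the terminal carbon of styrene 7, which puts oxygen at the anti-Markovnikov position. The alkene of 7 is traced to aldehyde 6 and the two benzyl ethers to the catechol of commercial 5. Ring B thus receives the same protecting group as ring A, so one final step removes them all.

**4 ⇒ 3 ⇒ 2 ⇒ 1.** The amide of 4 is traced to the ethyl ester 3, and the stereocentre to racemic 1 through an enzymatic kinetic resolution in which the (S)-alcohol is acylated to 2 and then released. The resolution stands at the first step, on the cheapest compound of the route, where losing the unwanted half costs least. The forward reaction has to distinguish a vinyl group from CH2CO2Et at the carbinol.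

## Alternatives that were turned down

**Alternative 1:** The C5–H bond is disconnected, so the target would come from the unprotected β-diketone A1, (E)-1-(3,4-dihydroxy-5-methoxyphenyl)-7-(4-hydroxy-3-methoxyphenyl)hept-1-ene-3,5-dione, put together by biomimetic condensation chemistry. In the forward key step a ketoreductase with its nicotinamide cofactor would deliver hydride to the non-conjugated C5 carbonyl and leave the C3 enone, giving the (R)-carbinol A2, (R,E)-1-(3,4-dihydroxy-5-methoxyphenyl)-5-hydroxy-7-(4-hydroxy-3-methoxyphenyl)hept-1-en-3-one; saturation of C1=C2 would finish.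
- For: it is by far the shortest plan, needs no protecting group, and the conjugation of C3 with ring B distinguishes the two carbonyls electronically.
- Against: A1 is largely enolised and the enol is conjugated through to ring B, so the C5 ketone is present only in part. Which carbonyl and which face are reduced, and whether the enone alkene or both carbonyls react, all depend on an enzyme that must be found by screening for a substrate with two bulky aryl ends. Nothing in the structure allows the outcome to be argued in advance. The free catechol is exposed to aerated buffer, and A2 is a β-hydroxy enone that dehydrates readily to a cross-conjugated dienone.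
- Comparison: on step economy and protecting-group economy this alternative is clearly stronger. The chosen route offers in its place a configuration fixed by a size-based resolution of a small substrate, and bench steps that each have a predictable course.

**Alternative 2:** The C5–C6 bond is disconnected into the ketal aldehyde A3, 2-(2-{2-[3,4-bis(benzyloxy)-5-methoxyphenyl]ethyl}-1,3-dioxolan-2-yl)acetaldehyde, and the dialkylzinc A4, bis{2-[4-(benzyloxy)-3-methoxyphenyl]ethyl}zinc, which would be made from styrene 14 by hydroboration and boron-to-zinc exchange. In the forward key step, under a titanium alkoxide and an enantiopure trans-1,2-bis(trifluoromethanesulfonamido)cyclohexane, one 2-arylethyl group adds to the aldehyde carbon and forms the C5–C6 bond and the stereocentre, giving A5, (R)-4-[4-(benzyloxy)-3-methoxyphenyl]-1-(2-{2-[3,4-bis(benzyloxy)-5-methoxyphenyl]ethyl}-1,3-dioxolan-2-yl)butan-2-ol. Ketal hydrolysis and hydrogenolysis follow.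
- For: the stereocentre and the complete skeleton arise in one catalytic C–C bond formation with no resolution, and the same styrene 14 serves.
- Against: A3 is a masked β-keto aldehyde that needs several steps of protection and redox adjustment, and it can eliminate a ketal oxygen to an enal under Lewis acid. Only one of the two alkyl groups of A4 is transferred and A4 is used in excess, so most of the ring A fragment is lost. The boron–zinc exchange is a pyrophoric operation. The final acid deketalisation acts on a β-hydroxy ketal and risks dehydration to the enone.
- Comparison: in setting C5 by catalysis and not by resolution this alternative is stronger. The chosen route offers a union that needs no carbonyl mask and releases only ethylene, and it confines the loss of the resolution to the first step on an inexpensive C5 ester.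

**Alternative 3:** The C2–C3 bond is disconnected into two carboxylic acid derivatives, the redox-active ester A6, 1,3-dioxoisoindolin-2-yl 3-[3,4-bis(benzyloxy)-5-methoxyphenyl]propanoate, and the thioester A7, S-(pyridin-2-yl) (R)-5-[4-(benzyloxy)-3-methoxyphenyl]-3-[(tert-butyldimethylsilyl)oxy]pentanethioate. In the forward key step a nickel–bipyridine catalyst with a metallic reductant generates the primary 2-arylethyl radical from A6 by electron transfer and decarboxylation. The acylnickel formed from A7 captures it, and reductive elimination forms the C2–C3 bond, giving A8, (R)-7-[4-(benzyloxy)-3-methoxyphenyl]-1-[3,4-bis(benzyloxy)-5-methoxyphenyl]-5-[(tert-butyldimethylsilyl)oxy]heptan-3-one. Desilylation and hydrogenolysis follow.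
- For: both partners are bench-stable, no organomagnesium reagent is needed, the ketone forms at the right oxidation level, and C5 could be set beforehand by asymmetric hydrogenation of a β-keto ester, which is catalytic and not limited to half the material.
- Against: the acid behind A7 needs about five steps and the one behind A6 about three. A β-silyloxy acylnickel can decarbonylate or eliminate, and the primary radical can dimerise or be reduced. A silyl ether must finally be removed from a β-silyloxy ketone, with a risk of elimination.
- Comparison: as a ketone-forming event it is at least as mild as the Grignard addition of step 8, and it avoids the resolution. The chosen route offers fewer steps, no silyl group, and a catalytic union at a position with no neighbouring functionality, followed by an end-game in which saturation and deprotection coincide.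

Key step: step 10

Remark on the chemistry: the lipase is assumed to follow its usual size-based preference for secondary alcohols, so that the (S)-enantiomer of 1 (vinyl as the smaller, CH2CO2Et as the larger group) is the one acylated; with the reverse preference the unreacted alcohol would be taken on as 3 and step 2 would fall away.

## Route

**Step 1**
Reactants: 1 ethyl 3-hydroxypent-4-enoate (racemic)
Product: 2 ethyl (S)-3-acetoxypent-4-enoate
Conditions: Burkholderia cepacia lipase (Amano PS, immobilised), vinyl acetate (3 equiv), MTBE, 30 °C, stopped short of half conversion; chromatography removes unreacted (R)-1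
Reagents that add atoms: vinyl acetate, CC(=O)OC=C
Why: Lipase-catalysed kinetic resolution by irreversible transesterification; the enzyme should acylate the enantiomer that places vinyl in its medium pocket and CH2CO2Et in its large pocket, which is the (S)-alcohol, and stopping before half conversion keeps the acetate enantiomerically enriched. This step sets the stereocentre that becomes C5 of the target.

**Step 2**
Reactants: 2 ethyl (S)-3-acetoxypent-4-enoate
Product: 3 ethyl (S)-3-hydroxypent-4-enoate
Conditions: HCl (0.2 equiv, 1.25 M in EtOH), EtOH, 0 °C → rt
Reagents that add atoms: none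
Why: Acid-catalysed transesterification cleaves the acetate at the acyl–oxygen bond, so the C–O bond at the stereocentre is not touched; in ethanol the ethyl ester only exchanges with itself, and acid avoids the E1cB loss of acetate that a basic cleavage would invite.

**Step 3**
Reactants: 3 ethyl (S)-3-hydroxypent-4-enoate
Product: 4 (S)-3-hydroxy-N-methoxy-N-methylpent-4-enamide
Conditions: MeNH(OMe)·HCl (1.6 equiv), iPrMgCl (4.2 equiv), THF, −20 → 0 °C; aq. NH4Cl
Reagents that add atoms: N,O-dimethylhydroxylamine hydrochloride, CNOC.Cl
Why: Weinreb amidation of an ester by the chloromagnesium amide formed in the flask; one further equivalent of iPrMgCl turns the hydroxyl into an inert magnesium alkoxide, and the stereocentre takes no part.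

**Step 4**
Reactants: 5 3,4-dihydroxy-5-methoxybenzaldehyde
Product: 6 3,4-bis(benzyloxy)-5-methoxybenzaldehyde
Conditions: BnBr (2.4 equiv), K2CO3 (3 equiv), DMF, 60 °C
Reagents that add atoms: benzyl bromide, BrCc1ccccc1
Why: Williamson ether synthesis on both catechol hydroxyls; the formyl group makes the phenols acidic enough for K2CO3 and is itself inert.

**Step 5**
Reactants: 6 3,4-bis(benzyloxy)-5-methoxybenzaldehyde
Product: 7 1,2-bis(benzyloxy)-3-methoxy-5-vinylbenzene
Conditions: Ph3PCH3Br (1.3 equiv), KOtBu (1.25 equiv), THF, 0 °C → rt
Reagents that add atoms: methyltriphenylphosphonium bromide, C[P+](c1ccccc1)(c1ccccc1)c1ccccc1.[Br-]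
Why: Wittig methylenation of an aromatic aldehyde with the non-stabilised ylide; benzyl and methyl ethers are inert.

**Step 6**
Reactants: 7 1,2-bis(benzyloxy)-3-methoxy-5-vinylbenzene
Product: 9 2-[3,4-bis(benzyloxy)-5-methoxyphenyl]ethan-1-ol, via alkylborane 8 (not isolated)
Conditions: 9-BBN (1.2 equiv), THF, 0 °C → rt; then 3 M NaOH, 30% H2O2, 0 °C → rt
Reagents that add atoms: hydrogen peroxide, OO
Why: Hydroboration–oxidation; 9-BBN places boron almost exclusively on the terminal carbon of a styrene, a preference the electron-rich ring reinforces, and oxidative migration with retention gives the primary alcohol.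

**Step 7**
Reactants: 9 2-[3,4-bis(benzyloxy)-5-methoxyphenyl]ethan-1-ol
Product: 10 1,2-bis(benzyloxy)-5-(2-bromoethyl)-3-methoxybenzene
Conditions: CBr4 (1.2 equiv), PPh3 (1.25 equiv), CH2Cl2, 0 °C
Reagents that add atoms: carbon tetrabromide, BrC(Br)(Br)Br
Why: Appel bromination of a primary alcohol by SN2 displacement of the oxyphosphonium group; the neutral conditions leave the benzyl ethers alone.

**Step 8**
Reactants: 10 1,2-bis(benzyloxy)-5-(2-bromoethyl)-3-methoxybenzene; 4 (S)-3-hydroxy-N-methoxy-N-methylpent-4-enamide
Product: 12 (S)-1-[3,4-bis(benzyloxy)-5-methoxyphenyl]-5-hydroxyhept-6-en-3-one, via Grignard reagent 11 (not isolated)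
Conditions: Mg turnings (I2 cat.), THF, rt → 40 °C; then 4 (0.4 equiv relative to 11), THF, −20 → 0 °C; cold 1 M HCl
Reagents that add atoms: none
Why: Weinreb ketone synthesis; the first equivalent of 11 deprotonates the hydroxyl and a second adds to the amide to give a magnesium-chelated tetrahedral intermediate that survives until the quench, so no tertiary alcohol can form. The amide enolate is too poor a leaving group for retro-aldol cleavage of the alkoxide, and the stereocentre is not touched.

**Step 9**
Reactants: 13 4-(benzyloxy)-3-methoxybenzaldehyde
Product: 14 1-(benzyloxy)-2-methoxy-4-vinylbenzene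
Conditions: Ph3PCH3Br (1.3 equiv), KOtBu (1.25 equiv), THF, 0 °C → rt
Reagents that add atoms: methyltriphenylphosphonium bromide, C[P+](c1ccccc1)(c1ccccc1)c1ccccc1.[Br-]
Why: Wittig methylenation of an aromatic aldehyde, as in step 5.

**Step 10**
Reactants: 12 (S)-1-[3,4-bis(benzyloxy)-5-methoxyphenyl]-5-hydroxyhept-6-en-3-one; 14 1-(benzyloxy)-2-methoxy-4-vinylbenzene
Product: 15 (S,E)-7-[4-(benzyloxy)-3-methoxyphenyl]-1-[3,4-bis(benzyloxy)-5-methoxyphenyl]-5-hydroxyhept-6-en-3-one
Conditions: RuCl2(=CHPh)(PCy3)(H2IMes) (second-generation Grubbs catalyst, 5 mol%), 14 (3 equiv), 1,4-benzoquinone (10 mol%), CH2Cl2 (0.1 M), 40 °C, argon sweep; Et3N-deactivated silica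
Reagents that add atoms: none
Why: Olefin cross-metathesis of a styrene with a secondary allylic alcohol, a well-established pairing for RuCl2(=CHPh)(PCy3)(H2IMes). After phosphine loss the ruthenium benzylidene undergoes [2+2] cycloaddition with the vinyl group of 12 or with 14, the ruthenacyclobutane cycloreverts, and the new ruthenium alkylidene is intercepted by the other alkene, so that the C6=C7 bond forms while ethylene is expelled and swept out, which drives the exchange. No ring is closed and no stereocentre is created; C5 is allylic to the reacting alkene but none of its bonds is touched, so its (S) configuration is carried through. The selectivity needed is cross coupling over homo coupling: 14 dimerises quickly but is used in excess, whereas the branched carbinol 12 dimerises slowly because of the substituent next to its alkene, so productive turnovers should funnel 12 into the cross product. The (E) geometry follows from thermodynamic control, since the 1,2-disubstituted styrenyl alkene equilibrates by secondary metathesis to the less strained isomer. The free hydroxyl is tolerated and is known to speed metathesis at the neighbouring alkene by hydrogen bonding to a chloride ligand. Double-bond migration by ruthenium hydrides, which would turn the allylic alcohol into a 1,3-diketone, is held back by 1,4-benzoquinone. The benzyl ethers, the methyl ethers and the ketone are inert to the carbene.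

**Step 11**
Reactants: 15 (S,E)-7-[4-(benzyloxy)-3-methoxyphenyl]-1-[3,4-bis(benzyloxy)-5-methoxyphenyl]-5-hydroxyhept-6-en-3-one
Product: 16 (R)-1-(3,4-dihydroxy-5-methoxyphenyl)-5-hydroxy-7-(4-hydroxy-3-methoxyphenyl)heptan-3-one
Conditions: H2 (1 atm), 10% Pd/C, degassed EtOAc/EtOH (4:1), rt; filtration under argon
Reagents that add atoms: none
Why: Heterogeneous hydrogenation saturates the C6=C7 bond and hydrogenolyses the three aryl benzyl ethers in one flask; in a neutral medium the alkene should be reduced faster than the allylic C5–O bond is cleaved, after which the carbinol is an ordinary secondary alcohol. The ketone, the methyl ethers and the stereocentre are unaffected, and the (S) label becomes (R) only because C6 loses its priority over C4.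

## Compound list

1 | ethyl 3-hydroxypent-4-enoate (racemic) | CCOC(=O)CC(O)C=C | starting material
2 | ethyl (S)-3-acetoxypent-4-enoate | C=C[C@@H](OC(C)=O)CC(=O)OCC | intermediate
3 | ethyl (S)-3-hydroxypent-4-enoate | C=C[C@@H](O)CC(=O)OCC | intermediate
4 | (S)-3-hydroxy-N-methoxy-N-methylpent-4-enamide | C=C[C@@H](O)CC(=O)N(C)OC | intermediate
5 | 3,4-dihydroxy-5-methoxybenzaldehyde | COc1cc(C=O)cc(O)c1O | starting material
6 | 3,4-bis(benzyloxy)-5-methoxybenzaldehyde | COc1cc(C=O)cc(OCc2ccccc2)c1OCc1ccccc1 | intermediate
7 | 1,2-bis(benzyloxy)-3-methoxy-5-vinylbenzene | COc1cc(C=C)cc(OCc2ccccc2)c1OCc1ccccc1 | intermediate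
8 | 9-{2-[3,4-bis(benzyloxy)-5-methoxyphenyl]ethyl}-9-borabicyclo[3.3.1]nonane | COc1cc(CCB2C3CCCC2CCC3)cc(OCc2ccccc2)c1OCc1ccccc1 | intermediate
9 | 2-[3,4-bis(benzyloxy)-5-methoxyphenyl]ethan-1-ol | COc1cc(CCO)cc(OCc2ccccc2)c1OCc1ccccc1 | intermediate
10 | 1,2-bis(benzyloxy)-5-(2-bromoethyl)-3-methoxybenzene | COc1cc(CCBr)cc(OCc2ccccc2)c1OCc1ccccc1 | intermediate
11 | {2-[3,4-bis(benzyloxy)-5-methoxyphenyl]ethyl}magnesium bromide | COc1cc(CC[Mg]Br)cc(OCc2ccccc2)c1OCc1ccccc1 | intermediate
12 | (S)-1-[3,4-bis(benzyloxy)-5-methoxyphenyl]-5-hydroxyhept-6-en-3-one | C=C[C@@H](O)CC(=O)CCc1cc(OCc2ccccc2)c(OCc2ccccc2)c(OC)c1 | intermediate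
13 | 4-(benzyloxy)-3-methoxybenzaldehyde | COc1cc(C=O)ccc1OCc1ccccc1 | starting material
14 | 1-(benzyloxy)-2-methoxy-4-vinylbenzene | COc1cc(C=C)ccc1OCc1ccccc1 | intermediate
15 | (S,E)-7-[4-(benzyloxy)-3-methoxyphenyl]-1-[3,4-bis(benzyloxy)-5-methoxyphenyl]-5-hydroxyhept-6-en-3-one | COc1cc(/C=C/[C@@H](O)CC(=O)CCc2cc(OCc3ccccc3)c(OCc3ccccc3)c(OC)c2)ccc1OCc1ccccc1 | intermediate
16 | (R)-1-(3,4-dihydroxy-5-methoxyphenyl)-5-hydroxy-7-(4-hydroxy-3-methoxyphenyl)heptan-3-one | COc1cc(CC[C@@H](O)CC(=O)CCc2cc(O)c(O)c(OC)c2)ccc1O | target

## Step count and least certain steps

Total step count: 11. Longest linear sequence: 7 steps (steps 4, 5, 6, 7, 8, 10, 11).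

**Step 10 (key step).** The most likely failure is incomplete conversion of the advanced ketone 12. Ruthenium hydrides formed as the catalyst ages can move the double bond of the allylic alcohol and give a 1,3-diketone that binds ruthenium. The C3 carbonyl can chelate the alkylidene formed at C6 and slow turnover. Self-metathesis of the electron-rich styrene depletes the partner. The fallback sets out from 3 and 14 and returns at 15. The metathesis is moved to the cheap ester 3, used in excess over 14 with the same catalyst, which should give ethyl (S,E)-5-[4-(benzyloxy)-3-methoxyphenyl]-3-hydroxypent-4-enoate F1, so that any loss falls on an inexpensive C5 compound. Amidation with MeNH(OMe)·HCl and iPrMgCl would then give (S,E)-5-[4-(benzyloxy)-3-methoxyphenyl]-3-hydroxy-N-methoxy-N-methylpent-4-enamide F2, and addition of the Grignard reagent 11 (2.5 equiv) would give 15.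

**Step 11.** The most likely failure is hydrogenolysis of the allylic C5–O bond on palladium before the C6=C7 bond is saturated, because the carbinol is allylic to an electron-rich styrenyl system; this would remove the hydroxyl. The fallback sets out from 15 and returns at 16 and separates the two reductions. Diimide, generated from dipotassium azodicarboxylate and AcOH in MeOH/CH2Cl2 at rt, cannot cleave C–O bonds and is not a carbonyl reagent. It should reduce the alkene to (R)-7-[4-(benzyloxy)-3-methoxyphenyl]-1-[3,4-bis(benzyloxy)-5-methoxyphenyl]-5-hydroxyheptan-3-one F3, in which the carbinol is no longer allylic. Hydrogenolysis of F3 over Pd/C then gives 16.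

**Step 8.** The most likely failure is incomplete acyl substitution. The magnesium alkoxide of 4 may aggregate or precipitate, Wurtz coupling during formation of 11 lowers its titre, and one equivalent of the four-step reagent is consumed as a base. The fallback sets out from 4 and returns at 12. Silylation with TESCl and imidazole would give (S)-N-methoxy-N-methyl-3-[(triethylsilyl)oxy]pent-4-enamide F4. Addition of 11 (1.3 equiv) in THF at 0 °C would give (S)-1-[3,4-bis(benzyloxy)-5-methoxyphenyl]-5-[(triethylsilyl)oxy]hept-6-en-3-one F5. AcOH/THF/H2O then removes the silyl group under acidic conditions that avoid β-elimination and releases 12.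

**Step 1.** The most likely failure is insufficient discrimination between the enantiomers, because vinyl and CH2CO2Et do not differ greatly in size; the acetate would then be enantiomerically impure. The fallback sets out from 10, returns at 12 and takes the stereocentre from the chiral pool, bypassing steps 1 to 3 and 8. Alkylation of 2-lithio-1,3-dithiane (1,3-dithiane, nBuLi, THF, −30 °C) with 10 would give 2-{2-[3,4-bis(benzyloxy)-5-methoxyphenyl]ethyl}-1,3-dithiane F6. A second lithiation and opening of purchased (R)-2-vinyloxirane (C=C[C@@H]1CO1) at its CH2 terminus would give (S)-1-(2-{2-[3,4-bis(benzyloxy)-5-methoxyphenyl]ethyl}-1,3-dithian-2-yl)but-3-en-2-ol F7. Unmasking with MeI and CaCO3 in aqueous MeCN then gives 12.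

## Further compounds

F1 | step 10 | ethyl (S,E)-5-[4-(benzyloxy)-3-methoxyphenyl]-3-hydroxypent-4-enoate | COc1cc(/C=C/[C@@H](O)CC(=O)OCC)ccc1OCc1ccccc1
F2 | step 10 | (S,E)-5-[4-(benzyloxy)-3-methoxyphenyl]-3-hydroxy-N-methoxy-N-methylpent-4-enamide | COc1cc(/C=C/[C@@H](O)CC(=O)N(C)OC)ccc1OCc1ccccc1
F3 | step 11 | (R)-7-[4-(benzyloxy)-3-methoxyphenyl]-1-[3,4-bis(benzyloxy)-5-methoxyphenyl]-5-hydroxyheptan-3-one | COc1cc(CC[C@@H](O)CC(=O)CCc2cc(OCc3ccccc3)c(OCc3ccccc3)c(OC)c2)ccc1OCc1ccccc1
F4 | step 8 | (S)-N-methoxy-N-methyl-3-[(triethylsilyl)oxy]pent-4-enamide | C=C[C@@H](O[Si](CC)(CC)CC)CC(=O)N(C)OC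
F5 | step 8 | (S)-1-[3,4-bis(benzyloxy)-5-methoxyphenyl]-5-[(triethylsilyl)oxy]hept-6-en-3-one | C=C[C@@H](O[Si](CC)(CC)CC)CC(=O)CCc1cc(OCc2ccccc2)c(OCc2ccccc2)c(OC)c1
F6 | step 1 | 2-{2-[3,4-bis(benzyloxy)-5-methoxyphenyl]ethyl}-1,3-dithiane | COc1cc(CCC2SCCCS2)cc(OCc2ccccc2)c1OCc1ccccc1
F7 | step 1 | (S)-1-(2-{2-[3,4-bis(benzyloxy)-5-methoxyphenyl]ethyl}-1,3-dithian-2-yl)but-3-en-2-ol | C=C[C@@H](O)CC1(CCc2cc(OCc3ccccc3)c(OCc3ccccc3)c(OC)c2)SCCCS1
A1 | alternative 1 | (E)-1-(3,4-dihydroxy-5-methoxyphenyl)-7-(4-hydroxy-3-methoxyphenyl)hept-1-ene-3,5-dione | COc1cc(CCC(=O)CC(=O)/C=C/c2cc(O)c(O)c(OC)c2)ccc1O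
A2 | alternative 1 | (R,E)-1-(3,4-dihydroxy-5-methoxyphenyl)-5-hydroxy-7-(4-hydroxy-3-methoxyphenyl)hept-1-en-3-one | COc1cc(CC[C@@H](O)CC(=O)/C=C/c2cc(O)c(O)c(OC)c2)ccc1O
A3 | alternative 2 | 2-(2-{2-[3,4-bis(benzyloxy)-5-methoxyphenyl]ethyl}-1,3-dioxolan-2-yl)acetaldehyde | O=CCC1(CCc2cc(OCc3ccccc3)c(OCc3ccccc3)c(OC)c2)OCCO1
A4 | alternative 2 | bis{2-[4-(benzyloxy)-3-methoxyphenyl]ethyl}zinc | COc1cc(CC[Zn]CCc2ccc(OCc3ccccc3)c(OC)c2)ccc1OCc1ccccc1
A5 | alternative 2 | (R)-4-[4-(benzyloxy)-3-methoxyphenyl]-1-(2-{2-[3,4-bis(benzyloxy)-5-methoxyphenyl]ethyl}-1,3-dioxolan-2-yl)butan-2-ol | COc1cc(CC[C@@H](O)CC2(CCc3cc(OCc4ccccc4)c(OCc4ccccc4)c(OC)c3)OCCO2)ccc1OCc1ccccc1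
A6 | alternative 3 | 1,3-dioxoisoindolin-2-yl 3-[3,4-bis(benzyloxy)-5-methoxyphenyl]propanoate | COc1cc(CCC(=O)ON2C(=O)c3ccccc3C2=O)cc(OCc2ccccc2)c1OCc1ccccc1
A7 | alternative 3 | S-(pyridin-2-yl) (R)-5-[4-(benzyloxy)-3-methoxyphenyl]-3-[(tert-butyldimethylsilyl)oxy]pentanethioate | COc1cc(CC[C@@H](O[Si](C)(C)C(C)(C)C)CC(=O)Sc2ccccn2)ccc1OCc1ccccc1
A8 | alternative 3 | (R)-7-[4-(benzyloxy)-3-methoxyphenyl]-1-[3,4-bis(benzyloxy)-5-methoxyphenyl]-5-[(tert-butyldimethylsilyl)oxy]heptan-3-one | COc1cc(CC[C@@H](O[Si](C)(C)C(C)(C)C)CC(=O)CCc2cc(OCc3ccccc3)c(OCc3ccccc3)c(OC)c2)ccc1OCc1ccccc1
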